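One constant could be read straight off the ochre run, the first-order rate constant k of product formation, rate = k·c_substrate, and I meant to carry it to two new flasks.

| setting | ochre | Sunday's | Monday's |
|---|---|---|---|
| substrate | 1 mM | 1.0 mM | 2.0 mM |
| partner | 0.74 mM | 1.10 mM | 1.10 mM |
| remark | run made earlier |  |  |
| time |  | 6.0 min | 4.0 min |

ochre run (percent of the substrate charged)

| time / s | product / % | substrate / % |
|---|---|---|
| 30.0 | 19.3 | 53.8 |
| 60.0 | 30.9 | 33.9 |
| 90.0 | 38.9 | 24.8 |
| 120 | 44.4 | 18.9 |

(standard deviation of a reading: 0.5 percentage points)



- the winner by amount of product, in percent of the substrate charged; "neither" if no more than 2 percentage points parts them (Sunday's / Monday's / neither)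
- how much product is there at the end, in percent of the substrate charged: Sunday's
- how much product is there at the end, in percent of the substrate charged: Monday's

Between its first and last readings the ochre run gained 25 percentage points of product, and dividing that by the area under the substrate curve gave k = 0.528 min⁻¹. For Sunday's flask k·t came to 3.17 and for Monday's to 2.11: this is the product clock N, the number of substrate lifetimes on the path to product that fit into the run.

At one end, with substrate going to product and nowhere else, the yield would be one minus exp(−N), which gave ceilings of 95.8 % for Sunday's and 87.9 % for Monday's. At the other end, the last ochre reading, at N = 1.06, held 44.4 % of a ceiling of 65.2 %, a share of 0.681. Joining the two, I expected 65.2 % for Sunday's and 59.8 % for Monday's, so Sunday's led by 5.4 points, more than the margin.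

One number was not quite enough: the ochre share had been 0.832 at the first reading, higher than at the last, and partner per substrate was 1.10 on Sunday's against 0.550 on Monday's.

The forecast differed from my reckoning, with 45 % for Sunday's, 64 % for Monday's and the win to Monday's, on a side reaction “which stops once partner runs out”. Sunday's came out ahead: that flask gave 60.9 %, against 56.4 % on Monday's.

    substrate → product (k = 0.00893 s⁻¹)
    substrate + partner ⇌ intermediate A (K = 350 L mol⁻¹, k = 11.1 L mol⁻¹ s⁻¹)
    intermediate A → intermediate C (k = 0.0225 s⁻¹)
    partner + intermediate C ⇌ intermediate D (K = 1890 L mol⁻¹, k = 8.19 L mol⁻¹ s⁻¹)
    intermediate D → decomposed reagent (k = 0.00989 s⁻¹)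
    substrate ⇌ intermediate B (K = 0.814, k = 0.00831 s⁻¹)

Against their ceilings these results are shares of 0.636 for Sunday's and 0.642 for Monday's. The neighbouring flask was Monday's read at 2.5 min, amounts held. There N was 1.32 and the ceiling 73.3 %, and Monday's share made that 47.1 %. That flask held 47.3 % of product, with 15 % of the substrate still unbound.

The readings are calculated on assumed constants, noise included.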